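The route rests on not starting from a phloroglucinol at all: ring A (C4a, C5, C6, C7, C8, C8a) is built by a cyclobutenone–siloxyalkyne benzannulation. In one operation the quaternary 1,1-dimethylallyl carbon is delivered on an sp alkyne carbon to what becomes C6, flanked by the C5 and C7 oxygens, with the C8a oxygen para to it, and the three oxygens emerge differentiated as free OH, silyl ether and methoxymethyl ether. The precursors are a triisopropylsilyl ynol ether carrying the 1,1-dimethylallyl group and 3-(methoxymethoxy)cyclobutenone. Acylation at C4a, catalytic asymmetric epoxidation and acid-triggered closure of ring C through the O1–C2 bond then give the (2R,3R)-flavanonol.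

Key step: step 4

Remark: the (S)-BINOL ligand in step 10 is assigned by analogy with unsubstituted chalcone, so the absolute configuration of 23 is to be verified and the ligand antipode used if the opposite sense is found; 7 is drawn as the diketone although it reacts as its enol.

Step 1
Reactants: 1 methyl 2,2-dimethylbut-3-enoate; 2 dibromomethane
Product: 5 1-(triisopropylsilyloxy)-3,3-dimethylpent-4-en-1-yne, via lithium dibromoenolate 3 (not isolated), via lithium ynolate 4 (not isolated)
Conditions: 2, lithium 2,2,6,6-tetramethylpiperidide (LiTMP), THF, −78 °C; then 1; then LiN(SiMe3)2; then n-BuLi, −78 °C to rt; then TIPSCl, −78 °C to rt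
Reagents that add atoms: triisopropylsilyl chloride, CC(C)[Si](Cl)(C(C)C)C(C)C
Why: Kowalski ester homologation, in which acylation of dibromomethyllithium and deprotonation give dibromoenolate 3, bromine–lithium exchange triggers a 1,2-shift to ynolate 4, and the bulky silyl chloride traps the ynolate on oxygen.

Step 2
Reactants: 6 3-ethoxycyclobut-2-en-1-one
Product: 7 cyclobutane-1,3-dione
Conditions: 1 M HCl (aq), 0 °C to rt; concentrate
Reagents that add atoms: water, O
Why: Acid hydrolysis of a vinylogous ester by addition–elimination at C3 is the established access to this dione, which is isolated as its crystalline enol.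

Step 3
Reactants: 7 cyclobutane-1,3-dione
Product: 8 3-(methoxymethoxy)cyclobut-2-en-1-one
Conditions: MOMCl, i-Pr2NEt, CH2Cl2, 0 °C
Reagents that add atoms: chloromethyl methyl ether, COCCl
Why: O-alkylation of the strongly acidic enol (a vinylogous carboxylic acid) by the hard electrophile MOMCl should give the vinylogous methoxymethyl ester, which is used without storage.

Step 4
Reactants: 5 1-(triisopropylsilyloxy)-3,3-dimethylpent-4-en-1-yne; 8 3-(methoxymethoxy)cyclobut-2-en-1-one
Product: 13 5-(methoxymethoxy)-2-(2-methylbut-3-en-2-yl)-3-(triisopropylsilyloxy)phenol, via vinylketene 9 (not isolated), via vinylcyclobutenone 10 (not isolated), via dienylketene 11 (not isolated), via cyclohexadienone 12 (not isolated)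
Conditions: 5 (1.2 equiv), toluene, 80 °C, then 110 °C
Reagents that add atoms: none
Why: Heating opens 8 by conrotatory 4π electrocyclic cleavage to the 2-alkoxyvinylketene 9, whose ketene C=C adds to the electron-rich ynol ether 5 in a polar [2+2] cycloaddition to give 4-vinylcyclobutenone 10; a second 4π opening gives dienylketene 11, which closes by 6π electrocyclisation to cyclohexadienone 12 and tautomerises to phenol 13, each stage driven by release of four-ring strain and finally by aromatisation. The closest known reaction type is the Danheiser benzannulation of cyclobutenones with trialkylsiloxyalkynes, which converts 3-alkylcyclobutenones and substituted siloxyalkynes into 2-substituted resorcinol monosilyl ethers; here it is applied with an alkoxy group at C3 of the cyclobutenone and a tertiary alkyl group on the alkyne. Ring A is closed by thermal disrotatory 6π electrocyclisation of 11 (bond between the former carbonyl carbon and the former C4 of 8), after the alkyne has been inserted between C1 and C2 of 8 through the transient four-membered ring of 10. No stereocentre remains in 13, the single racemic stereocentre of 10 being lost on the way. The step needs the regiochemistry of the ketene–alkyne cycloaddition, and this is set by the polarisation of the ynol ether: its nucleophilic carbon, the one carrying the 1,1-dimethylallyl group, bonds to the electrophilic ketene carbonyl carbon, so the quaternary carbon ends between the new hydroxyl and the siloxy group with the methoxymethoxy group para to it. The quaternary centre is never forged at a crowded arene position because it arrives on a linear sp carbon, and the hindered phenol formed should be a poor trap for ketene, so little aryl ester is expected.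

Step 5
Reactants: 13 5-(methoxymethoxy)-2-(2-methylbut-3-en-2-yl)-3-(triisopropylsilyloxy)phenol
Product: 14 1,3-bis(triisopropylsilyloxy)-5-(methoxymethoxy)-2-(2-methylbut-3-en-2-yl)benzene
Conditions: TIPSOTf, 2,6-lutidine, CH2Cl2, 0 °C to rt
Reagents that add atoms: triisopropylsilyl trifluoromethanesulfonate, CC(C)[Si](OS(=O)(=O)C(F)(F)F)(C(C)C)C(C)C
Why: Silylation of a hindered phenol with a silyl triflate and a hindered pyridine base should tolerate the acetal at low temperature and makes the two open ring positions equivalent, which removes any regiochemical question from the next step.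

Step 6
Reactants: 14 1,3-bis(triisopropylsilyloxy)-5-(methoxymethoxy)-2-(2-methylbut-3-en-2-yl)benzene
Product: 15 2-bromo-1-(methoxymethoxy)-3,5-bis(triisopropylsilyloxy)-4-(2-methylbut-3-en-2-yl)benzene
Conditions: NBS (1.0 equiv), CH2Cl2, −78 to −20 °C
Reagents that add atoms: N-bromosuccinimide, O=C1CCC(=O)N1Br
Why: Electrophilic aromatic bromination of a phloroglucinol triether is fast at low temperature, either open position gives the same monobromide, and the isolated vinyl group (no allylic hydrogen, far less nucleophilic than the arene) should be left alone.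

Step 7
Reactants: 16 4-hydroxybenzaldehyde
Product: 17 4-(triisopropylsilyloxy)benzaldehyde
Conditions: TIPSCl, imidazole, DMF, rt
Reagents that add atoms: triisopropylsilyl chloride, CC(C)[Si](Cl)(C(C)C)C(C)C
Why: Standard imidazole-promoted silylation of an unhindered phenol.

Step 8
Reactants: 17 4-(triisopropylsilyloxy)benzaldehyde; 18 diethyl (N-methoxy-N-methylcarbamoylmethyl)phosphonate
Product: 19 (E)-N-methoxy-N-methyl-3-[4-(triisopropylsilyloxy)phenyl]prop-2-enamide
Conditions: NaH, THF, 0 °C; then 17, 0 °C to rt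
Reagents that add atoms: none
Why: Horner–Wadsworth–Emmons olefination with an amide-stabilised phosphonate should give the (E)-alkene through the thermodynamically controlled oxaphosphetane pathway.

Step 9
Reactants: 15 2-bromo-1-(methoxymethoxy)-3,5-bis(triisopropylsilyloxy)-4-(2-methylbut-3-en-2-yl)benzene; 19 (E)-N-methoxy-N-methyl-3-[4-(triisopropylsilyloxy)phenyl]prop-2-enamide
Product: 22 (E)-1-[2-(methoxymethoxy)-5-(2-methylbut-3-en-2-yl)-4,6-bis(triisopropylsilyloxy)phenyl]-3-[4-(triisopropylsilyloxy)phenyl]prop-2-en-1-one, via aryllithium 20 (not isolated), via lithium hemiaminal 21 (not isolated)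
Conditions: t-BuLi (2.0 equiv), Et2O, −78 °C; then 19 in THF, −78 to −50 °C; then AcOH, −78 °C
Reagents that add atoms: none
Why: Bromine–lithium exchange is fast at −78 °C and the aryllithium should be acylated once through the chelated adduct 21 (Weinreb ketone synthesis), the low temperature and cold acidic quench forestalling 1,3 O-to-C silyl migration and the E geometry being carried over unchanged.

Step 10
Reactants: 22 (E)-1-[2-(methoxymethoxy)-5-(2-methylbut-3-en-2-yl)-4,6-bis(triisopropylsilyloxy)phenyl]-3-[4-(triisopropylsilyloxy)phenyl]prop-2-en-1-one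
Product: 23 [(2R,3S)-3-[4-(triisopropylsilyloxy)phenyl]oxiran-2-yl][2-(methoxymethoxy)-5-(2-methylbut-3-en-2-yl)-4,6-bis(triisopropylsilyloxy)phenyl]methanone
Conditions: La(O-iPr)3 (10 mol %), (S)-BINOL (10 mol %), Ph3As=O (10 mol %), t-BuOOH (decane), 4 Å MS, THF, rt
Reagents that add atoms: tert-butyl hydroperoxide, CC(C)(C)OO
Why: Catalytic asymmetric nucleophilic (Weitz–Scheffer-type) epoxidation in which the chiral lanthanum–BINOL peroxide adds to one enantioface at Cβ and ring closure with loss of tert-butoxide keeps the E geometry as a trans epoxide, so both stereocentres (αR, βS) are set by the ligand hand, while the non-aqueous, near-neutral medium should spare the aryl silyl ethers and the nucleophilic oxidant ignores the isolated vinyl group.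

Step 11
Reactants: 23 [(2R,3S)-3-[4-(triisopropylsilyloxy)phenyl]oxiran-2-yl][2-(methoxymethoxy)-5-(2-methylbut-3-en-2-yl)-4,6-bis(triisopropylsilyloxy)phenyl]methanone
Product: 25 (2R,3R)-3-hydroxy-6-(2-methylbut-3-en-2-yl)-5,7-bis(triisopropylsilyloxy)-2-[4-(triisopropylsilyloxy)phenyl]chroman-4-one, via phenol epoxide 24 (not isolated)
Conditions: TsOH·H2O (0.3 equiv), MeOH–CH2Cl2, 0 °C to rt
Reagents that add atoms: none
Why: Acid-catalysed acetal cleavage frees only the phenol para to the 1,1-dimethylallyl group, which opens the protonated epoxide at the benzylic, 4-siloxyphenyl-stabilised carbon in a 6-endo-tet sense with inversion (βS becomes 2R) while C3 (αR) is untouched, giving the 2,3-trans diequatorial (2R,3R) product, which is also the thermodynamic outcome should benzylic solvolysis precede closure; the sulfonate counter-ion avoids halohydrin formation and double inversion.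

Step 12
Reactants: 25 (2R,3R)-3-hydroxy-6-(2-methylbut-3-en-2-yl)-5,7-bis(triisopropylsilyloxy)-2-[4-(triisopropylsilyloxy)phenyl]chroman-4-one
Product: 26 (2R,3R)-3,5,7-trihydroxy-2-(4-hydroxyphenyl)-6-(2-methylbut-3-en-2-yl)chroman-4-one (CNP0527000.1)
Conditions: Bu4NF (3.5 equiv), AcOH (3.5 equiv), THF, 0 °C to rt
Reagents that add atoms: none
Why: Fluoride-mediated cleavage of the three aryl silyl ethers, buffered with acetic acid so that no phenoxide-induced ring opening, C2 epimerisation or oxidation to the flavonol should occur.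

Compound list
1 | methyl 2,2-dimethylbut-3-enoate | C=CC(C)(C)C(=O)OC | starting material
2 | dibromomethane | BrCBr | starting material
3 | lithium 1,1-dibromo-3,3-dimethylpenta-1,4-dien-2-olate | C=CC(C)(C)C(O[Li])=C(Br)Br | intermediate
4 | lithium 3,3-dimethylpent-4-en-1-yn-1-olate | C=CC(C)(C)C#CO[Li] | intermediate
5 | 1-(triisopropylsilyloxy)-3,3-dimethylpent-4-en-1-yne | C=CC(C)(C)C#CO[Si](C(C)C)(C(C)C)C(C)C | intermediate
6 | 3-ethoxycyclobut-2-en-1-one | CCOC1=CC(=O)C1 | starting material
7 | cyclobutane-1,3-dione | O=C1CC(=O)C1 | intermediate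
8 | 3-(methoxymethoxy)cyclobut-2-en-1-one | COCOC1=CC(=O)C1 | intermediate
9 | 3-(methoxymethoxy)buta-1,3-dien-1-one | C=C(OCOC)C=C=O | intermediate
10 | 4-[1-(methoxymethoxy)ethenyl]-2-(2-methylbut-3-en-2-yl)-3-(triisopropylsilyloxy)cyclobut-2-en-1-one (racemic) | C=CC(C)(C)C1=C(O[Si](C(C)C)(C(C)C)C(C)C)C(C(=C)OCOC)C1=O | intermediate
11 | (3E)-5-(methoxymethoxy)-2-(2-methylbut-3-en-2-yl)-3-(triisopropylsilyloxy)hexa-1,3,5-trien-1-one | C=CC(C)(C)C(=C=O)/C(O[Si](C(C)C)(C(C)C)C(C)C)=C\C(=C)OCOC | intermediate
12 | 5-(methoxymethoxy)-2-(2-methylbut-3-en-2-yl)-3-(triisopropylsilyloxy)cyclohexa-2,4-dien-1-one | O=C1CC(OCOC)=CC(O[Si](C(C)C)(C(C)C)C(C)C)=C1C(C)(C)C=C | intermediate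
13 | 5-(methoxymethoxy)-2-(2-methylbut-3-en-2-yl)-3-(triisopropylsilyloxy)phenol | C=CC(C)(C)c1c(O)cc(OCOC)cc1O[Si](C(C)C)(C(C)C)C(C)C | intermediate
14 | 1,3-bis(triisopropylsilyloxy)-5-(methoxymethoxy)-2-(2-methylbut-3-en-2-yl)benzene | C=CC(C)(C)c1c(O[Si](C(C)C)(C(C)C)C(C)C)cc(OCOC)cc1O[Si](C(C)C)(C(C)C)C(C)C | intermediate
15 | 2-bromo-1-(methoxymethoxy)-3,5-bis(triisopropylsilyloxy)-4-(2-methylbut-3-en-2-yl)benzene | C=CC(C)(C)c1c(O[Si](C(C)C)(C(C)C)C(C)C)cc(OCOC)c(Br)c1O[Si](C(C)C)(C(C)C)C(C)C | intermediate
16 | 4-hydroxybenzaldehyde | O=Cc1ccc(O)cc1 | starting material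
17 | 4-(triisopropylsilyloxy)benzaldehyde | O=Cc1ccc(O[Si](C(C)C)(C(C)C)C(C)C)cc1 | intermediate
18 | diethyl (N-methoxy-N-methylcarbamoylmethyl)phosphonate | CCOP(=O)(CC(=O)N(C)OC)OCC | starting material
19 | (E)-N-methoxy-N-methyl-3-[4-(triisopropylsilyloxy)phenyl]prop-2-enamide | CON(C)C(=O)/C=C/c1ccc(O[Si](C(C)C)(C(C)C)C(C)C)cc1 | intermediate
20 | [2-(methoxymethoxy)-5-(2-methylbut-3-en-2-yl)-4,6-bis(triisopropylsilyloxy)phenyl]lithium | C=CC(C)(C)c1c(O[Si](C(C)C)(C(C)C)C(C)C)cc(OCOC)c([Li])c1O[Si](C(C)C)(C(C)C)C(C)C | intermediate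
21 | lithium (E)-1-[methoxy(methyl)amino]-1-[2-(methoxymethoxy)-5-(2-methylbut-3-en-2-yl)-4,6-bis(triisopropylsilyloxy)phenyl]-3-[4-(triisopropylsilyloxy)phenyl]prop-2-en-1-olate | C=CC(C)(C)c1c(O[Si](C(C)C)(C(C)C)C(C)C)cc(OCOC)c(C(O[Li])(N(C)OC)/C=C/c2ccc(O[Si](C(C)C)(C(C)C)C(C)C)cc2)c1O[Si](C(C)C)(C(C)C)C(C)C | intermediate
22 | (E)-1-[2-(methoxymethoxy)-5-(2-methylbut-3-en-2-yl)-4,6-bis(triisopropylsilyloxy)phenyl]-3-[4-(triisopropylsilyloxy)phenyl]prop-2-en-1-one | C=CC(C)(C)c1c(O[Si](C(C)C)(C(C)C)C(C)C)cc(OCOC)c(C(=O)/C=C/c2ccc(O[Si](C(C)C)(C(C)C)C(C)C)cc2)c1O[Si](C(C)C)(C(C)C)C(C)C | intermediate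
23 | [(2R,3S)-3-[4-(triisopropylsilyloxy)phenyl]oxiran-2-yl][2-(methoxymethoxy)-5-(2-methylbut-3-en-2-yl)-4,6-bis(triisopropylsilyloxy)phenyl]methanone | C=CC(C)(C)c1c(O[Si](C(C)C)(C(C)C)C(C)C)cc(OCOC)c(C(=O)[C@@H]2O[C@H]2c3ccc(O[Si](C(C)C)(C(C)C)C(C)C)cc3)c1O[Si](C(C)C)(C(C)C)C(C)C | intermediate
24 | [(2R,3S)-3-[4-(triisopropylsilyloxy)phenyl]oxiran-2-yl][2-hydroxy-5-(2-methylbut-3-en-2-yl)-4,6-bis(triisopropylsilyloxy)phenyl]methanone | C=CC(C)(C)c1c(O[Si](C(C)C)(C(C)C)C(C)C)cc(O)c(C(=O)[C@@H]2O[C@H]2c3ccc(O[Si](C(C)C)(C(C)C)C(C)C)cc3)c1O[Si](C(C)C)(C(C)C)C(C)C | intermediate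
25 | (2R,3R)-3-hydroxy-6-(2-methylbut-3-en-2-yl)-5,7-bis(triisopropylsilyloxy)-2-[4-(triisopropylsilyloxy)phenyl]chroman-4-one | C=CC(C)(C)c1c(O[Si](C(C)C)(C(C)C)C(C)C)cc2c(c1O[Si](C(C)C)(C(C)C)C(C)C)C(=O)[C@H](O)[C@@H](c1ccc(O[Si](C(C)C)(C(C)C)C(C)C)cc1)O2 | intermediate
26 | (2R,3R)-3,5,7-trihydroxy-2-(4-hydroxyphenyl)-6-(2-methylbut-3-en-2-yl)chroman-4-one (CNP0527000.1) | C=CC(C)(C)c1c(O)cc2c(c1O)C(=O)[C@H](O)[C@@H](c1ccc(O)cc1)O2 | target

Total step count: 12. Longest linear sequence: 9 steps (6 to 26 through steps 2, 3, 4, 5, 6, 9, 10, 11 and 12).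

Steps most likely to fail

Step 4. The 3-alkoxy group stabilises 8 as a vinylogous ester, so thermal ring opening may need temperatures at which 8 or the ynol ether degrade, and the electron-rich vinylketene may dimerise faster than the hindered tertiary ynol ether captures it. The fallback generates the same vinylketene at room temperature by a photochemical Wolff rearrangement; it sets out from 5 and comes back to the route at 13. Butane-2,3-dione is O-alkylated at its enol (MOMCl, i-Pr2NEt, CH2Cl2) to give 3-(methoxymethoxy)but-3-en-2-one F1. The kinetic enolate of F1 (LiN(SiMe3)2, THF, −78 °C) is trifluoroacetylated with 2,2,2-trifluoroethyl trifluoroacetate to 1,1,1-trifluoro-5-(methoxymethoxy)hex-5-ene-2,4-dione F2. Detrifluoroacetylative diazo transfer (MsN3, Et3N, H2O, MeCN) then gives 1-diazo-3-(methoxymethoxy)but-3-en-2-one F3. Irradiation of F3 with an excess of 5 (254 to 300 nm, ClCH2CH2Cl, rt) should release 9 at low stationary concentration, and brief warming to 80 °C should carry the material through 10, 11 and 12 to 13.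

Step 9. Acylation of the doubly ortho-substituted aryllithium by the amide may be slower than 1,3 O-to-C silyl migration or proton capture once the mixture is warmed. The fallback uses a far more reactive electrophile and a separate oxidation; it sets out from 15 and 19 and comes back at 22. Amide 19 is reduced (i-Bu2AlH, THF, −78 °C) to (E)-3-[4-(triisopropylsilyloxy)phenyl]prop-2-enal F4. Aryllithium 20, made from 15 as in step 9, should add to F4 within minutes at −78 °C to give racemic (E)-1-[2-(methoxymethoxy)-5-(2-methylbut-3-en-2-yl)-4,6-bis(triisopropylsilyloxy)phenyl]-3-[4-(triisopropylsilyloxy)phenyl]prop-2-en-1-ol F5. Oxidation of this allylic, benzylic alcohol (MnO2, CH2Cl2, rt) removes the stereocentre and gives 22.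

Step 10. The twisted, congested aryl enone may react slowly and with poor facial discrimination at the catalyst, and a long exposure to hydroperoxide may erode the aryl silyl ethers. The fallback sets the two stereocentres on an unhindered amide before the fragments are joined; it sets out from 17 and 15 and comes back at 23. Horner–Wadsworth–Emmons olefination of 17 with diethyl (2-morpholino-2-oxoethyl)phosphonate (NaH, THF) gives (E)-1-(morpholin-4-yl)-3-[4-(triisopropylsilyloxy)phenyl]prop-2-en-1-one F6. Catalytic asymmetric epoxidation of this amide (Sm(O-iPr)3, BINOL of the hand that delivers the 2R,3S product, Ph3As=O, t-BuOOH, 4 Å MS, THF) should give morpholin-4-yl[(2R,3S)-3-[4-(triisopropylsilyloxy)phenyl]oxiran-2-yl]methanone F7. Aryllithium 20, made from 15 at −78 °C, is acylated by F7 through lithium morpholine hemiaminal F8, and a cold AcOH quench releases 23, from which steps 11 and 12 follow unchanged.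

Further compounds
F1 | step 4 | 3-(methoxymethoxy)but-3-en-2-one | CC(=O)C(=C)OCOC
F2 | step 4 | 1,1,1-trifluoro-5-(methoxymethoxy)hex-5-ene-2,4-dione | C=C(OCOC)C(=O)CC(=O)C(F)(F)F
F3 | step 4 | 1-diazo-3-(methoxymethoxy)but-3-en-2-one | C=C(OCOC)C(=O)C=[N+]=[N-]
F4 | step 9 | (E)-3-[4-(triisopropylsilyloxy)phenyl]prop-2-enal | O=C/C=C/c1ccc(O[Si](C(C)C)(C(C)C)C(C)C)cc1
F5 | step 9 | (E)-1-[2-(methoxymethoxy)-5-(2-methylbut-3-en-2-yl)-4,6-bis(triisopropylsilyloxy)phenyl]-3-[4-(triisopropylsilyloxy)phenyl]prop-2-en-1-ol (racemic) | C=CC(C)(C)c1c(O[Si](C(C)C)(C(C)C)C(C)C)cc(OCOC)c(C(O)/C=C/c2ccc(O[Si](C(C)C)(C(C)C)C(C)C)cc2)c1O[Si](C(C)C)(C(C)C)C(C)C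
F6 | step 10 | (E)-1-(morpholin-4-yl)-3-[4-(triisopropylsilyloxy)phenyl]prop-2-en-1-one | O=C(/C=C/c1ccc(O[Si](C(C)C)(C(C)C)C(C)C)cc1)N1CCOCC1
F7 | step 10 | morpholin-4-yl[(2R,3S)-3-[4-(triisopropylsilyloxy)phenyl]oxiran-2-yl]methanone | O=C([C@@H]1O[C@H]1c2ccc(O[Si](C(C)C)(C(C)C)C(C)C)cc2)N3CCOCC3
F8 | step 10 | lithium [2-(methoxymethoxy)-5-(2-methylbut-3-en-2-yl)-4,6-bis(triisopropylsilyloxy)phenyl](morpholin-4-yl)[(2R,3S)-3-[4-(triisopropylsilyloxy)phenyl]oxiran-2-yl]methanolate | C=CC(C)(C)c1c(O[Si](C(C)C)(C(C)C)C(C)C)cc(OCOC)c(C(O[Li])(N2CCOCC2)[C@@H]3O[C@H]3c4ccc(O[Si](C(C)C)(C(C)C)C(C)C)cc4)c1O[Si](C(C)C)(C(C)C)C(C)C
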